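Which flask ends with more bis adduct: amber, cold throughout, or ochre, warm for its first half? And is ochre's warm stretch worth running?

| flask | substrate | partner | temperature | remark | time |
|---|---|---|---|---|---|
| alder | 0.050 M | 3 equiv | −18 °C | run made earlier |  |
| elm | 0.20 M | 3 equiv | −1 °C | run made earlier |  |
| cedar | 0.10 M | 6 equiv | −18 °C | run made earlier |  |
| amber | 0.10 M | 3.00 equiv |  | at −25 °C throughout | 3.0 min |
| ochre | 0.10 M | 3.00 equiv |  | at 5 °C until 1.5 min, from then on at −25 °C | 3.0 min |

| run | time / min | bis adduct / % | substrate / % |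
|---|---|---|---|
| alder | 0.833 | 0 | 94.9 |
| alder | 2.50 | 1.9 | 84.5 |
| alder | 4.00 | 3.3 | 75.8 |
| alder | 6.00 | 5.7 | 65.2 |
| alder | 10.0 | 12.5 | 47.4 |
| elm | 0.250 | 5.6 | 66.2 |
| elm | 0.417 | 11.7 | 49.0 |
| elm | 0.833 | 28.8 | 22.9 |
| elm | 1.50 | 46.8 | 10.6 |
| elm | 3.00 | 65.0 | 4.6 |
| cedar | 0.833 | 2.5 | 79.4 |
| cedar | 1.33 | 5.0 | 67.3 |
| cedar | 2.50 | 13.4 | 44.3 |
| cedar | 5.00 | 32.7 | 16.2 |
| cedar | 10.0 | 54.3 | 5.0 |

(readings scatter by 0.3 percentage points)

* which of the two ends with the higher amount of bis adduct, in percent of the substrate charged ("neither" if they lie within 2 percentage points) (amber / ochre / neither)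
* bis adduct at the end, in percent of the substrate charged, amber
* bis adduct at the end, in percent of the substrate charged, ochre

- the analysis behind the earlier runs scatters by 0.3 percentage points, standard deviation
- a reading or a percentage of bis adduct counts all its forms, free or not
- a reading of substrate is of its free form alone

Early on, partner stands in excess and substrate loss is roughly pseudo-first-order, so a rate constant k can be read from one early substrate reading, taking partner at its charge:

k = −ln(substrate fraction) / (partner charge × time)

Alder at 2.50 min reads 0.449 M⁻¹ min⁻¹, and elm at 0.250 min reads 2.75 M⁻¹ min⁻¹. Together they give an activation energy E, with T the temperature: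

E = R ln(k_elm / k_alder) / (1/T_alder − 1/T_elm) = 61.5 kJ mol⁻¹

Suppose both steps are first order in partner and share E. At equal equivalents, a flask then repeats the elm curve on a changed clock, with c the substrate charge:

ρ = exp[(E/R)(1/T_elm − 1/T)] × c / c_elm

For ochre's warm stretch this is 0.899, and at −25 °C it is 0.0360. This pace ratio ρ, the rate in a flask divided by the rate in elm at equal conversion, holds no time: one flask minute counts as ρ elm minutes. As a check, alder at 10.0 min maps to 0.408 min of elm. Alder reads 12.5% there, and elm reads 11.7% at 0.417 min.

Ochre's clock, τ, adds its two stretches: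

τ = 1.35 min + 0.0540 min = 1.40 min

Amber's clock reaches 0.108 min. Interpolating elm puts ochre near 44.2%. Taking early bis adduct as the square of the clock from elm's first reading puts amber near 1.05%. The warm stretch therefore stays in the next run, and the cold stretch counts for far less on the clock.

The forecast says ochre, with 1.2% for amber and 45.5% for ochre: “I therefore scale from the runs empirically”. Both its figures stand above the reckoning here.

The flasks give ochre: 1.46% for amber and 44.6% for ochre.

    substrate + partner → single product + by-product (k = 0.0733 M⁻¹ s⁻¹, Ea = 60.0 kJ mol⁻¹)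
    partner + single product → bis adduct + by-product (k = 0.0868 M⁻¹ s⁻¹, Ea = 60.0 kJ mol⁻¹)
    substrate + bis adduct ⇌ idle adduct, settled at all times (K = 24.0 M⁻¹, ΔH = −56.0 kJ mol⁻¹)
    single product → decomposed reagent (k = 0.00227 s⁻¹, Ea = 74.0 kJ mol⁻¹)
    (constants at 5 °C)

With ρ at 0.899, ochre stood at 43.2% bis adduct at the change of temperature and ended at 44.6%. A partner charge of 2.69 equiv or 3.34 equiv moves ochre's result by 5 points. The neighbouring flask is amber kept at 0 °C. Its ρ is 0.552, so its clock reaches 1.66 min, a little past elm's reading of 46.8% at 1.50 min. That flask ends at 49.7% bis adduct.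

The data stem from a simulated flask for substances that don't exist; the scatter is artificial.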